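All runs are simulated with constants of no real substance, noise included.

The shift lead and the process chemist read the same two runs and agree on the flask dawn, which lies between them in charge, but they part over what the extra 5.00 h of summer bring.

| setting | Monday's | Saturday's | dawn | summer |
|---|---|---|---|---|
| substrate | 0.47 M | 1.9 M | 0.94 M | 0.94 M |
| remark | run made earlier | run made earlier |  |  |
| time |  |  | 10 h | 15 h |

| run | time / h | intermediate A / % | intermediate B / % | substrate / % | target / % |
|---|---|---|---|---|---|
| Monday's | 0.833 | 3.1 | 80.6 | 10.4 | 5.9 |
| Monday's | 1.33 | 3.2 | 83.2 | 3.3 | 10.0 |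
| Monday's | 2.00 | 3.0 | 79.1 | 0.4 | 16.7 |
| Monday's | 4.00 | 3.7 | 64.1 | 0 | 32.2 |
| Monday's | 6.00 | 4.3 | 51.5 | 0 | 44.8 |
| Monday's | 10.0 | 4.9 | 33.3 | 0.4 | 62.1 |
| Saturday's | 0.667 | 2.5 | 75.9 | 17.1 | 4.0 |
| Saturday's | 2.00 | 3.1 | 78.7 | 1.0 | 17.3 |
| Saturday's | 4.00 | 2.6 | 62.8 | 0 | 34.3 |
| Saturday's | 5.00 | 3.4 | 56.0 | 0 | 41.4 |
| Saturday's | 8.00 | 3.1 | 39.3 | 0 | 58.0 |
| Saturday's | 10.0 | 3.3 | 30.9 | 0.2 | 66.7 |

(readings scatter by 0.3 percentage points)

- target is meant together with its crystals
- solid, in amounts per volume of the solution: crystals
- the numbers in the tables scatter with a standard deviation of 0.3 percentage points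
- candidate steps: intermediate B <-> target; substrate -> intermediate B; crystals <-> target; target <-> intermediate A; substrate -> intermediate A

- which of these there is most of at the end, counted by the substrate in it, dawn (target / intermediate A / intermediate B / substrate)
- which of these there is most of at the end, counted by the substrate in it, summer (target / intermediate A / intermediate B / substrate)
- final amount of the leader among these, as a percentage of the substrate charged, in dawn
- final amount of the leader among these, as a percentage of the substrate charged, in summer

The shift lead holds that the target simply grows at a steady rate, a zero-order line, and so lays Monday's gain of 17 percentage points between 6.00 h and 10.0 h onward from Monday's last reading, which gives 83.7% at the time of summer.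

The chemist holds that intermediate B decays towards a floor, one molar amount for every charge. From 2.00 h to 10.0 h, the factor on intermediate B was 2.55 in Saturday's run and 2.38 in Monday's, and a floor of 0.0227 M makes the two factors equal. Above that floor the readings give 5.78 h as the excess half-life, the time in which the intermediate B standing above the floor halves, a pseudo-first-order decay.

On that view intermediate B at a fixed time is a straight line in the charge, so I put dawn at 0.298 M of it and summer at 0.174 M. Taking intermediate A as the mean of the last two readings and the rest as target, I get 64.2% and 77.4%.

The forecast, on the chemist's side, names target and target as leaders with 65% and 77%, reading in the runs “a small reverse flow from target held at its solubility by crystals”.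

The flask gives target first in both, 64.8% in dawn and 78.0% in summer, so the line stood 5.7 points too high. The line does fit a late stretch shorter than 5.78 h: from 8.00 h to 10.0 h, Saturday's run gained 8.7 points, and the slope of the line gives 8.7 points over that time.

    intermediate B ⇌ target (K = 2.00, k = 3.40 × 10⁻⁵ /s)
    substrate → intermediate B (k = 7.10 × 10⁻⁴ /s)
    crystals ⇌ target, rate k3*(cs3 - [target]) while solid is left; crystals form when [target] > cs3 (solubility = 0.0510 M, k = 0.00760 /s)
    target ⇌ intermediate A (K = 0.690, k = 8.30 × 10⁻⁶ /s)
    substrate → intermediate A (k = 2.40 × 10⁻⁵ /s)

The excess half-life of 5.78 h stands beside the forward half-life of intermediate B into target in dawn, 5.7 h, which is longer than the relaxation half-life of that step both ways, 3.78 h. Carried from dawn's 31.8% it gives 18.5% of intermediate B for summer, where the flask holds 18.5%, and carried from Monday's share at 2.00 h to the neighbour with 0.38 M of substrate it gives 34.0%, where that neighbour holds 34.4%.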